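The readings come from a simulation for an exercise, noise included.

A percentage point is the unit to think in: each reading here scatters by 0.5 percentage points.

| flask | left-handed substrate | right-handed substrate | coupling partner | precatalyst | remark | time |
|---|---|---|---|---|---|---|
| south | 10 mM | 10 mM | 40 mM | 0.20 mM | the very flask that is asked about, followed so far |  |
| west | 10 mM | 10 mM | 40 mM | 0.40 mM | run made earlier |  |
| flask | 10 mM | 10 mM | 40.0 mM | 0.20 mM |  | 20 h |

| run | time / h | left-handed substrate / % | right-handed substrate / % | left-handed product / % |
|---|---|---|---|---|
| south | 0.833 | 49.1 | 50.8 | 0 |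
| south | 1.50 | 49.4 | 50.5 | 0.2 |
| south | 3.00 | 49.8 | 49.9 | 0.4 |
| south | 5.00 | 49.2 | 50.2 | 0.8 |
| south | 10.0 | 47.9 | 49.8 | 3.1 |
| west | 2.00 | 50.0 | 49.0 | 1.1 |
| west | 5.00 | 48.3 | 49.4 | 1.8 |
| west | 10.0 | 45.9 | 48.9 | 5.9 |
| west | 15.0 | 44.1 | 47.4 | 7.9 |
| west | 20.0 | 42.8 | 44.8 | 11.3 |

(standard deviation of a reading: 0.5 percentage points)

* part of the left-handed substrate and right-handed substrate charged together that has reacted at 20 h
* excess of left-handed product over right-handed product in the product at 20 h
* excess of right-handed substrate over left-handed substrate among what is left of the two at 20 h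

Two numbers in west don't seem to go together at 20.0 h. The two substrates and left-handed product still add up to 98.9%, so the product looks purely left-handed, yet right-handed substrate has lost 5.2 points beside 7.2 points for left-handed substrate.

My reading is that right-handed substrate turns into left-handed substrate (racemisation), in proportion to the gap between them, while the catalyst draws on left-handed substrate. The gap then keeps pace with that draw. West's last three readings give, with their scatter:

2.8 points ÷ (5.4 points in 10.0 h) = 5.12 h, the lag: the gap divided by the rate of left-handed product.

The flask has half of west's precatalyst, so I halve west's rate and product, which gives my own c of 5.65%: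

gap = lag × rate = 1.4 points

eS = gap ÷ what is left = 1.47%

The forecast gives c 6%, eP 90% and eS 2.7%, saying “Both substrates therefore appear to funnel to left-handed product”. Its eS stands above mine.

The flask gives c 6.61%, eP 98.1% and eS 1.90%.

    coupling partner + free catalyst + left-handed substrate → free catalyst + left-handed product (k = 4800 M⁻² h⁻¹)
    coupling partner + free catalyst + right-handed substrate → free catalyst + right-handed product (k = 45.0 M⁻² h⁻¹)
    left-handed substrate ⇌ right-handed substrate (k = 0.100 h⁻¹)
    2 free catalyst → spent catalyst A (k = 190 M⁻¹ h⁻¹)
    free catalyst → spent catalyst B (k = 0.0370 h⁻¹)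
    precatalyst ⇌ free catalyst (K = 0.460, k = 0.0580 h⁻¹)

From 10.0 h to 20.0 h the flask gained 3.8 points of left-handed product, and the lag turns that rate into a gap of 1.9 points, against the 1.8 points it holds. The relaxation half-life of the two substrates by racemisation alone, both ways together, is 3.47 h, short against 20 h. The flask's c stays at 6.61% in part because of the length of the run, for one ten times as long reaches 28.8%. The neighbour flask with 0.50 mM of precatalyst made 14.0% of left-handed product in 20 h, so the lag times that mean rate gives 3.6 points, and that neighbour's gap stands at 3.5 points.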